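# Total synthesis of polymatin A

## Retrosynthetic overview

1. Polymatin A ⇐ late angeloylation of C8–OH and desilylation of C9–O on a macrolactone carrying C8–OPMB / C9–OTBS.
2. Ten-membered carbocycle first, then the trans-γ-lactone: intramolecular Cr(II) (Nozaki–Hiyama–Kishi type) allylation forming C6–C7 from an enal / (Z)-2-(bromomethyl)enoate, then lactonisation.
3. Bromomethyl-enoate ⇐ Morita–Baylis–Hillman reaction on a C7 aldehyde. The C1=C10 enoate (ring-cis) ⇐ propargylic alcohol by syn-hydrostannation, iodination and Pd methoxycarbonylation.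
4. Propargylic alcohol ⇐ C1–C6 alkyne (from geranyl acetate) + C7–C9 glyceraldehyde unit; C9 set by Noyori transfer hydrogenation of the ynone.
5. C7–C9 unit ⇐ lipase desymmetrisation of achiral 2-O-PMB-glycerol, which sets C8.

Atom labels C1–C15 follow germacrane numbering of the target: lactone C12(=O)–O–C6, C11=C13H2, C4–CH3 is C15, C10–CO2Me is C14.

Assumption: 2-O-PMB-glycerol is acylated by the lipase with the same pro-chiral preference reported for 2-O-benzylglycerol, giving the (S)-monoacetate. If the opposite sense were found, the same enzyme in hydrolysis mode on the diacetate gives the required enantiomer.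

## Route

**Step 1**
Reactants: 1, 2-phenyl-1,3-dioxan-5-ol (1,3-O-benzylideneglycerol; achiral)
Product: 2, 5-[(4-methoxybenzyl)oxy]-2-phenyl-1,3-dioxane
Conditions: NaH, PMBCl, TBAI (cat.), THF/DMF, 0 °C → rt
Reagents that add atoms: 4-methoxybenzyl chloride, COc1ccc(CCl)cc1
Why: Williamson etherification of the only free hydroxyl; the acetal masks both primary hydroxyls, so the product stays achiral.

**Step 2**
Reactants: 2
Product: 3, 2-[(4-methoxybenzyl)oxy]propane-1,3-diol (prochiral)
Conditions: p-TsOH·H2O (cat.), MeOH, rt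
Reagents that add atoms: none
Why: Acid-catalysed transacetalisation removes the benzylidene as PhCH(OMe)2; the PMB ether tolerates catalytic acid at rt.

**Step 3**
Reactants: 3
Product: 4, (S)-3-hydroxy-2-[(4-methoxybenzyl)oxy]propyl acetate
Conditions: lipase (Pseudomonas fluorescens lipase, Amano AK), vinyl acetate, rt
Reagents that add atoms: vinyl acetate, CC(=O)OC=C
Why: Lipase-catalysed irreversible transesterification acylates one enantiotopic CH2OH of the prochiral diol (enzymatic desymmetrisation), creating the C8 stereocentre. About 95% ee is expected by analogy with the benzyl series, and slight over-acylation removes the minor enantiomer.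

**Step 4**
Reactants: 4
Product: 5, (R)-2-[(4-methoxybenzyl)oxy]-3-[(triethylsilyl)oxy]propyl acetate
Conditions: TESCl, imidazole, CH2Cl2, 0 °C
Reagents that add atoms: chlorotriethylsilane, CC[Si](Cl)(CC)CC
Why: Silylation of the free primary hydroxyl (the future C7 arm); the stereocentre is untouched and the descriptor changes only through CIP priorities.

**Step 5**
Reactants: 5
Product: 6, (R)-2-[(4-methoxybenzyl)oxy]-3-[(triethylsilyl)oxy]propan-1-ol
Conditions: DIBAL-H (2.2 equiv), CH2Cl2, −78 °C; Rochelle salt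
Reagents that add atoms: none
Why: Reductive removal of the acetate at low temperature avoids the basic methanolysis that could cleave or migrate the TES group.

**Step 6**
Reactants: 6
Product: 7, (S)-2-[(4-methoxybenzyl)oxy]-3-[(triethylsilyl)oxy]propanal (used crude)
Conditions: Dess–Martin periodinane, NaHCO3, CH2Cl2, 0 °C → rt
Reagents that add atoms: none
Why: Buffered Dess–Martin oxidation gives the α-alkoxy aldehyde (the future C9 carbon) without base-mediated epimerisation.

**Step 7**
Reactants: 8, geranyl acetate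
Product: 9, (2E)-3-methyl-6-oxohex-2-en-1-yl acetate
Conditions: O3 (1.0 equiv, Sudan III end point), CH2Cl2, pyridine, −78 °C; then Me2S
Reagents that add atoms: ozone, [O-][O+]=O
Why: Chemoselective ozonolysis: the electron-rich terminal trisubstituted alkene reacts far faster than the 2,3-alkene deactivated by the allylic acetate, and the 2E geometry (future C4=C5) is retained.

**Step 8**
Reactants: 9
Product: 10, (2E)-3-methylhept-2-en-6-yn-1-ol
Conditions: dimethyl (1-diazo-2-oxopropyl)phosphonate, K2CO3, MeOH, 0 °C → rt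
Reagents that add atoms: Ohira–Bestmann reagent, COP(=O)(OC)C(=[N+]=[N-])C(C)=O
Why: Seyferth–Gilbert/Ohira–Bestmann homologation converts the aldehyde into the terminal alkyne (adds C10); the K2CO3/MeOH medium also methanolyses the acetate.

**Step 9**
Reactants: 10
Product: 11, tert-butyldimethyl{[(2E)-3-methylhept-2-en-6-yn-1-yl]oxy}silane
Conditions: TBSCl, imidazole, DMF, rt
Reagents that add atoms: tert-butyldimethylsilyl chloride, CC(C)(C)[Si](C)(C)Cl
Why: Standard silylation of the primary allylic alcohol (C6–O), needed for the acetylide chemistry.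

**Step 10**
Reactants: 11 and 7
Product: 12, (2S,8E)-10-(TBSO)-2-(PMBO)-8-methyl-1-(TESO)dec-8-en-4-yn-3-ol, mixture of C3 (= C9) epimers
Conditions: 11, n-BuLi, THF, −78 °C; then 7, −78 °C
Reagents that add atoms: none
Why: Lithium acetylide addition to the aldehyde forms the C9–C10 bond; the epimer mixture is irrelevant because the carbinol is oxidised next.

**Step 11**
Reactants: 12
Product: 13, (2S,8E)-10-(TBSO)-2-(PMBO)-8-methyl-1-(TESO)dec-8-en-4-yn-3-one
Conditions: Dess–Martin periodinane, NaHCO3, CH2Cl2, 0 °C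
Reagents that add atoms: none
Why: Mild non-basic oxidation of the propargylic alcohol to the ynone leaves the adjacent α-alkoxy centre intact.

**Step 12**
Reactants: 13
Product: 14, (2S,3S,8E)-10-(TBSO)-2-(PMBO)-8-methyl-1-(TESO)dec-8-en-4-yn-3-ol (C8 S, C9 S; threo)
Conditions: Ru[(R,R)-TsDPEN](p-cymene) (3 mol %), i-PrOH, rt
Reagents that add atoms: none
Why: Noyori asymmetric transfer hydrogenation of the ynone is catalyst-controlled (the alkynyl group takes the aryl role) and base-free. The (R,R)-catalyst delivers hydride to give the 9S carbinol regardless of the neighbouring stereocentre.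

**Step 13**
Reactants: 14
Product: 15, (2S,3R,4E,8E)-10-(TBSO)-2-(PMBO)-8-methyl-4-(tributylstannyl)-1-(TESO)deca-4,8-dien-3-ol
Conditions: Bu3SnH, PdCl2(PPh3)2 (5 mol %), THF, 0 °C → rt
Reagents that add atoms: tributyltin hydride, CCCC[SnH](CCCC)CCCC
Why: Pd-catalysed syn-hydrostannation places tin on the alkyne carbon proximal to the free propargylic hydroxyl (C10) and H on C1. The cis addition fixes C2 cis to C9, which is the required 1(10) geometry.

**Step 14**
Reactants: 15
Product: 16, (2S,3R,4E,8E)-4-iodo-10-(TBSO)-2-(PMBO)-8-methyl-1-(TESO)deca-4,8-dien-3-ol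
Conditions: I2, CH2Cl2, 0 °C; Na2S2O3
Reagents that add atoms: iodine, II
Why: Iododestannylation proceeds with retention of alkene geometry; the other alkenes and ethers are inert at 0 °C.

**Step 15**
Reactants: 16
Product: 17, (2S,3R,4E,8E)-3,10-bis(TBSO)-4-iodo-2-(PMBO)-8-methyl-1-(TESO)deca-4,8-diene
Conditions: TBSOTf, 2,6-lutidine, CH2Cl2, −78 → 0 °C
Reagents that add atoms: TBS triflate, CC(C)(C)[Si](C)(C)OS(=O)(=O)C(F)(F)F
Why: Silylation of the hindered secondary allylic alcohol (C9–O) with the reactive triflate; this group stays until the last step.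

**Step 16**
Reactants: 17
Product: 18, methyl (2E,6E)-8-(TBSO)-2-[(1S,2S)-1-(TBSO)-2-(PMBO)-3-(TESO)propyl]-6-methylocta-2,6-dienoate
Conditions: Pd(OAc)2 (10 mol %), dppf, CO (1 atm), Et3N, MeOH/DMF (1:4), 60 °C
Reagents that add atoms: carbon monoxide, [C-]#[O+]; methanol, CO
Why: Pd-catalysed methoxycarbonylation of the vinyl iodide (oxidative addition, CO insertion, methanolysis) installs C14 with retention, so CO2Me is trans to C2.

**Step 17**
Reactants: 18
Product: 19, methyl (2E,6E)-8-(TBSO)-2-[(1S,2S)-1-(TBSO)-3-hydroxy-2-(PMBO)propyl]-6-methylocta-2,6-dienoate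
Conditions: PPTS (cat.), MeOH/CH2Cl2, 0 °C
Reagents that add atoms: none
Why: Acid-catalysed solvolysis removes the primary TES ether, which is roughly two orders of magnitude more labile than the primary and secondary TBS ethers.

**Step 18**
Reactants: 19
Product: 20, methyl (2E,6E)-8-(TBSO)-2-[(1S,2R)-1-(TBSO)-2-(PMBO)-3-oxopropyl]-6-methylocta-2,6-dienoate (C7 aldehyde)
Conditions: Dess–Martin periodinane, NaHCO3, CH2Cl2, 0 °C → rt
Reagents that add atoms: none
Why: Neutral oxidation to the α-alkoxy aldehyde; C8 is spatially unchanged and only its descriptor changes.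

**Step 19**
Reactants: 20 and 21, methyl acrylate
Product: 22, Morita–Baylis–Hillman adduct: as 20 with C7 now CH(OH)–C(=CH2)CO2Me; mixture of C7 epimers
Conditions: DABCO (1 equiv), methyl acrylate (neat, excess), rt, 3–5 d
Reagents that add atoms: methyl acrylate, C=CC(=O)OC
Why: Morita–Baylis–Hillman reaction: the DABCO–acrylate zwitterion adds to the electrophilic α-alkoxy aldehyde and introduces C11–C13. The new C7 carbinol centre is inconsequential because it becomes sp2 in step 22.

**Step 20**
Reactants: 22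
Product: 23, C6-alcohol: as 22 with C6–OH free
Conditions: HF·pyridine, pyridine, THF, 0 °C
Reagents that add atoms: none
Why: Buffered HF·pyridine cleaves the unhindered primary allylic TBS ether much faster than the hindered secondary TBS ether at C9.

**Step 21**
Reactants: 23
Product: 24, enal: as 23 with C6 oxidised to the (E)-3-methyl-enal
Conditions: TEMPO (10 mol %), PhI(OAc)2, CH2Cl2, rt
Reagents that add atoms: none
Why: TEMPO/PhI(OAc)2 oxidises only the primary allylic alcohol and does not touch the secondary Baylis–Hillman alcohol. It does not isomerise the 4E alkene, as in geraniol → geranial.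

**Step 22**
Reactants: 24
Product: 25, methyl (2E,6E)-2-[(1S,2S,3Z)-4-(bromomethyl)-1-(TBSO)-5-methoxy-2-(PMBO)-5-oxopent-3-en-1-yl]-6-methyl-8-oxoocta-2,6-dienoate
Conditions: NBS, Me2S, CH2Cl2, −20 → 0 °C
Reagents that add atoms: N-bromosuccinimide, BrN1C(=O)CCC1=O
Why: Corey–Kim activation of the Baylis–Hillman alcohol followed by SN2′ attack of bromide gives the conjugated (Z)-2-(bromomethyl)enoate; the aldehyde, enoate and ethers are inert.

**Step 23**
Reactants: 25
Product: 26, macrolactone (6R,7S,8S,9S): 8-O-PMB-9-O-TBS-8-desangeloylpolymatin A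
Conditions: CrCl2 (10 equiv), THF, rt, syringe-pump addition (final 2 mM); then p-TsOH·H2O (cat.), CH2Cl2, rt
Reagents that add atoms: none
Why: Nozaki–Hiyama–Kishi-type Cr(II) allylation. The allylchromium adds through C7 to the enal in a chair transition state with both ring tethers pseudo-equatorial, giving the 6,7-anti adduct and hence the trans-lactone, as in Cr(II) closures of related germacranolide precursors. A(1,3) strain holds H-8 in the alkene plane, so C6 bonds to the C7 face anti to the C8–C9 bond, giving 6R,7S. The C6 alkoxide then lactonises onto the C12 ester.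

**Step 24**
Reactants: 26
Product: 27, 8-hydroxy macrolactone (9-O-TBS-8-desangeloylpolymatin A; descriptors 6R,7R,8S,9S, where the C7 descriptor changes only because of CIP priority)
Conditions: DDQ, CH2Cl2/pH 7 buffer (10:1), 0 °C
Reagents that add atoms: none
Why: Oxidative cleavage of the PMB ether by DDQ under buffered conditions; the silyl ether, lactone, enoate and alkenes are untouched.

**Step 25**
Reactants: 27 and 28, angelic acid [(Z)-2-methylbut-2-enoic acid]
Product: 29, 9-O-TBS-polymatin A
Conditions: 28, 2,4,6-trichlorobenzoyl chloride, Et3N, toluene, rt; then 27, 75 °C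
Reagents that add atoms: angelic acid, C/C=C(/C)C(=O)O
Why: Yamaguchi-type mixed-anhydride acylation esterifies the hindered C8 hydroxyl with retention at C8. Omitting a nucleophilic catalyst avoids Z→E isomerisation of the angelate to the tiglate.

**Step 26**
Reactants: 29
Product: 30, polymatin A
Conditions: HF·pyridine, THF/pyridine, 0 °C → rt
Reagents that add atoms: none
Why: Mildly acidic, non-nucleophilic desilylation frees C9–OH without acyl migration, angelate isomerisation or conjugate addition to the α-methylene lactone.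

## Compound list

1 | 2-phenyl-1,3-dioxan-5-ol (cis/trans immaterial, both achiral) | OC1COC(c2ccccc2)OC1 | starting material
2 | 5-[(4-methoxybenzyl)oxy]-2-phenyl-1,3-dioxane | COc1ccc(COC2COC(c3ccccc3)OC2)cc1 | intermediate
3 | 2-[(4-methoxybenzyl)oxy]propane-1,3-diol | COc1ccc(COC(CO)CO)cc1 | intermediate
4 | (S)-3-hydroxy-2-[(4-methoxybenzyl)oxy]propyl acetate | CC(=O)OC[C@@H](OCc1ccc(OC)cc1)CO | intermediate
5 | (R)-2-[(4-methoxybenzyl)oxy]-3-[(triethylsilyl)oxy]propyl acetate | CC(=O)OC[C@@H](OCc1ccc(OC)cc1)CO[Si](CC)(CC)CC | intermediate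
6 | (R)-2-[(4-methoxybenzyl)oxy]-3-[(triethylsilyl)oxy]propan-1-ol | OC[C@@H](OCc1ccc(OC)cc1)CO[Si](CC)(CC)CC | intermediate
7 | (S)-2-[(4-methoxybenzyl)oxy]-3-[(triethylsilyl)oxy]propanal | O=C[C@@H](OCc1ccc(OC)cc1)CO[Si](CC)(CC)CC | intermediate
8 | geranyl acetate | CC(C)=CCC/C(C)=C/COC(C)=O | starting material
9 | (2E)-3-methyl-6-oxohex-2-en-1-yl acetate | O=CCC/C(C)=C/COC(C)=O | intermediate
10 | (2E)-3-methylhept-2-en-6-yn-1-ol | C#CCC/C(C)=C/CO | intermediate
11 | TBS ether of 10 | C#CCC/C(C)=C/CO[Si](C)(C)C(C)(C)C | intermediate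
12 | propargylic alcohol, C9 epimers | CC(C)(C)[Si](C)(C)OC/C=C(\C)CCC#CC(O)[C@@H](OCc1ccc(OC)cc1)CO[Si](CC)(CC)CC | intermediate
13 | ynone | CC(C)(C)[Si](C)(C)OC/C=C(\C)CCC#CC(=O)[C@@H](OCc1ccc(OC)cc1)CO[Si](CC)(CC)CC | intermediate
14 | (8S,9S)-propargylic alcohol | CC(C)(C)[Si](C)(C)OC/C=C(\C)CCC#C[C@H](O)[C@@H](OCc1ccc(OC)cc1)CO[Si](CC)(CC)CC | intermediate
15 | C10 vinylstannane | CC(C)(C)[Si](C)(C)OC/C=C(\C)CC/C=C(/[Sn](CCCC)(CCCC)CCCC)[C@H](O)[C@@H](OCc1ccc(OC)cc1)CO[Si](CC)(CC)CC | intermediate
16 | C10 vinyl iodide | CC(C)(C)[Si](C)(C)OC/C=C(\C)CC/C=C(/I)[C@H](O)[C@@H](OCc1ccc(OC)cc1)CO[Si](CC)(CC)CC | intermediate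
17 | vinyl iodide, C9–OTBS | CC(C)(C)[Si](C)(C)OC/C=C(\C)CC/C=C(/I)[C@H](O[Si](C)(C)C(C)(C)C)[C@@H](OCc1ccc(OC)cc1)CO[Si](CC)(CC)CC | intermediate
18 | C14 methyl ester, C7–OTES | CC(C)(C)[Si](C)(C)OC/C=C(\C)CC/C=C(/C(=O)OC)[C@H](O[Si](C)(C)C(C)(C)C)[C@@H](OCc1ccc(OC)cc1)CO[Si](CC)(CC)CC | intermediate
19 | C7 alcohol | CC(C)(C)[Si](C)(C)OC/C=C(\C)CC/C=C(/C(=O)OC)[C@H](O[Si](C)(C)C(C)(C)C)[C@@H](OCc1ccc(OC)cc1)CO | intermediate
20 | C7 aldehyde | CC(C)(C)[Si](C)(C)OC/C=C(\C)CC/C=C(/C(=O)OC)[C@H](O[Si](C)(C)C(C)(C)C)[C@@H](OCc1ccc(OC)cc1)C=O | intermediate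
21 | methyl acrylate | C=CC(=O)OC | starting material
22 | Baylis–Hillman adduct, C7 epimers | CC(C)(C)[Si](C)(C)OC/C=C(\C)CC/C=C(/C(=O)OC)[C@H](O[Si](C)(C)C(C)(C)C)[C@@H](OCc1ccc(OC)cc1)C(O)C(=C)C(=O)OC | intermediate
23 | C6 alcohol | OC/C=C(\C)CC/C=C(/C(=O)OC)[C@H](O[Si](C)(C)C(C)(C)C)[C@@H](OCc1ccc(OC)cc1)C(O)C(=C)C(=O)OC | intermediate
24 | C6 enal | O=C/C=C(\C)CC/C=C(/C(=O)OC)[C@H](O[Si](C)(C)C(C)(C)C)[C@@H](OCc1ccc(OC)cc1)C(O)C(=C)C(=O)OC | intermediate
25 | (Z)-allylic bromide / enal | O=C/C=C(\C)CC/C=C(/C(=O)OC)[C@H](O[Si](C)(C)C(C)(C)C)[C@@H](OCc1ccc(OC)cc1)/C=C(\CBr)C(=O)OC | intermediate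
26 | macrolactone, 8-OPMB, 9-OTBS | C=C1C(=O)O[C@@H]2/C=C(\C)CC/C=C(/C(=O)OC)[C@H](O[Si](C)(C)C(C)(C)C)[C@@H](OCc3ccc(OC)cc3)[C@@H]12 | intermediate
27 | macrolactone, 8-OH, 9-OTBS | C=C1C(=O)O[C@@H]2/C=C(\C)CC/C=C(/C(=O)OC)[C@H](O[Si](C)(C)C(C)(C)C)[C@@H](O)[C@@H]12 | intermediate
28 | angelic acid | C/C=C(/C)C(=O)O | starting material
29 | 9-O-TBS-polymatin A | C=C1C(=O)O[C@@H]2/C=C(\C)CC/C=C(/C(=O)OC)[C@H](O[Si](C)(C)C(C)(C)C)[C@@H](OC(=O)/C(C)=C\C)[C@@H]12 | intermediate
30 | polymatin A, methyl (3aS,4S,5S,6E,10E,11aR)-5-hydroxy-10-methyl-3-methylidene-4-{[(2Z)-2-methylbut-2-enoyl]oxy}-2-oxo-2,3,3a,4,5,8,9,11a-octahydrocyclodeca[b]furan-6-carboxylate | C=C1C(=O)O[C@@H]2/C=C(\C)CC/C=C(/C(=O)OC)[C@H](O)[C@@H](OC(=O)/C(C)=C\C)[C@@H]12 | target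

## Summary

Total step count: 26.
Longest linear sequence: 23 steps (steps 1–6, then 10–26, from 1). The geranyl acetate branch is 3 steps before the union.

Three steps most likely to fail, each with a fallback:

1. **Step 23 (Cr(II) macrocyclisation).** The ring closure sets both C6 and C7, and the predicted 6R,7S outcome rests on a transition-state model and class precedent, not on a directly analogous substrate; yield of a ten-membered ring is also a concern. Fallback: replace the allyl bromide with a configurationally defined propargylic mesylate at C7 (TMS-acetylene addition to 20, oxidation, Noyori reduction, mesylation). Then carry out a Marshall Pd(0)/Et2Zn allenylzinc addition to the C6 enal, which transfers the mesylate chirality to C7 and gives the anti homopropargylic alcohol. Build the trans α-methylene lactone afterwards by Pd-catalysed cyclocarbonylation of that alcohol.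

2. **Step 13 (hydrostannation regiochemistry).** Tin must go to C10; a significant amount of the C1 regioisomer would erode the route. Fallback: reverse the polarity at C10. Make the methyl (Z)-2-iodo-enoate from aldehyde 9 by Wittig reaction with Ph3P=C(I)CO2Me, so the ester and geometry are already in place. Couple it to aldehyde 7 by Nozaki–Hiyama–Kishi reaction (CrCl2/NiCl2), and correct C9 if needed by oxidation and CBS reduction.

3. **Step 25 (angeloylation of the hindered C8–OH).** Risks are low conversion and isomerisation to the tiglate. Fallback: build the angelate on the molecule. Acylate C8–OH with 2-[bis(2,2,2-trifluoroethoxy)phosphoryl]propanoic acid (DCC), then run a Z-selective Still–Gennari olefination with acetaldehyde (KHMDS, 18-crown-6, −78 °C).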